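The route rests on cutting the cis-1,3-disubstituted 2,2-dimethylcyclobutane at its CH2–CH(CH2-core) and CMe2–CH(isopropenyl) bonds. In the precursor, artemisia ketone, the future core CH2 (as C=O) and the future isopropenyl carbon (as CMe2) are directly bonded, so the senecioyl and vinyl groups form a 1,5-hexadien-3-one. Its crossed [2+2] photocycloaddition closes both ring bonds in one operation as a bicyclo[2.1.1]hexan-2-one whose two-carbon bridge enforces the cis relation. Norrish cleavage of that bridge then releases isopropenyl and formyl groups; the resolved aldehyde is joined to a chromanone core by reductive alkylation, followed by dearomatising prenylation.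

Key step: step 2

Assumption: the sense of induction of the (S)-SEGPHOS/rhodium catalyst (step 7) and of the (R,R)-DACH-phenyl/palladium catalyst (step 14) is taken from the closest analogies, and the wanted aminal of step 4 is taken to be one separable fraction; if a sense is reversed, the antipodal ligand (or the other fraction) is used with no other change.

Step 1
Reactants: 1 3-methylbut-2-enoyl chloride; 2 trimethyl(3-methylbut-2-en-1-yl)silane
Product: 3 3,3,6-trimethylhepta-1,5-dien-4-one (artemisia ketone)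
Conditions: AlCl3 (1.05 equiv), CH2Cl2, −78 °C; aq. NaHCO3
Reagents that add atoms: none
Why: Lewis-acid-promoted SE2' acylation of an allylsilane (Hosomi–Sakurai type): the acylium from 1 attacks the γ-carbon of 2, which places the CMe2 carbon between the carbonyl and the new vinyl group; no stereocentre is formed.

Step 2
Reactants: 3 3,3,6-trimethylhepta-1,5-dien-4-one
Product: 4 rac-3,3,5,5-tetramethylbicyclo[2.1.1]hexan-2-one
Conditions: hν (350 nm, Pyrex), degassed pentane (0.02 M), 20 °C
Reagents that add atoms: none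
Why: Excitation of the conjugated enone (n→π*) and intersystem crossing give the enone triplet, which bonds to the tethered vinyl group to a 1,4-biradical that collapses to the cyclobutane; the closest known reaction type is the crossed intramolecular [2+2] photocycloaddition of 1,5-hexadien-3-ones to bicyclo[2.1.1]hexan-2-ones (rule of five). The five-membered ring closes first, either 5-exo-trig (enone CMe2 onto the internal vinyl CH) or 5-endo-trig (enone α-CH onto the vinyl CH2), and the four-membered ring then closes by 1,4-biradical recombination, so the CH2–CH and CMe2–CH bonds of the future cyclobutane are both made in this operation. The two new stereocentres are the bridgeheads; their relative configuration is dictated by the two-carbon C(=O)–CMe2 bridge, which can span only one face of the cyclobutane, so the later cis-1,3 relation is built in, while the absolute configuration is not controlled (racemate, resolved in steps 4 and 5). The step needs crossed and not straight regiochemistry and no 1,3-acyl shift: the two-atom tether would make the straight mode a strained bicyclo[2.2.0] closure, the gem-dimethyl group favours the folded conformer, and 350 nm light addresses only the conjugated enone and leaves 4 unexcited.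

Step 3
Reactants: 4 rac-3,3,5,5-tetramethylbicyclo[2.1.1]hexan-2-one
Product: 5 rac-cis-(1S*,3S*)-2,2-dimethyl-3-(prop-1-en-2-yl)cyclobutane-1-carbaldehyde
Conditions: hν (300 nm), degassed MeCN (0.05 M), 20 °C, stopped at partial conversion (4 recycled)
Reagents that add atoms: none
Why: Norrish α-cleavage (type 1) of the strained α-quaternary ketone breaks the C(=O)–CMe2 bond to an acyl/tertiary-alkyl biradical held cis on the cyclobutane; because the ring hydrogens lie on the opposite face, the acyl radical can only take a methyl hydrogen (disproportionation, as in the photolysis of camphor to campholenal), which should give the aldehyde and the isopropenyl group with the cis ring configuration untouched.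

Step 4
Reactants: 5 rac-cis-(1S*,3S*)-2,2-dimethyl-3-(prop-1-en-2-yl)cyclobutane-1-carbaldehyde; 6 (1R,2R)-N,N'-dimethyl-1,2-diphenylethane-1,2-diamine
Product: 7 (4R,5R)-2-[(1S,3S)-2,2-dimethyl-3-(prop-1-en-2-yl)cyclobutyl]-1,3-dimethyl-4,5-diphenylimidazolidine
Conditions: 4 Å molecular sieves, Et2O, rt; separation of the two diastereomers on Et3N-washed silica gel
Reagents that add atoms: none
Why: Aminal formation of an aldehyde with a C2-symmetric secondary 1,2-diamine is neutral and creates no new stereocentre, so the two enantiomers of 5 become two diastereomeric imidazolidines that should be separable (resolution through diastereomeric derivatives); the (1S,3S) isomer is kept.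

Step 5
Reactants: 7 (4R,5R)-2-[(1S,3S)-2,2-dimethyl-3-(prop-1-en-2-yl)cyclobutyl]-1,3-dimethyl-4,5-diphenylimidazolidine
Product: 8 (1S,3S)-2,2-dimethyl-3-(prop-1-en-2-yl)cyclobutane-1-carbaldehyde
Conditions: 2% aq. HCl, Et2O, 0 °C, 10 min; aqueous phase basified (NaOH) to recover 6
Reagents that add atoms: water (O)
Why: Brief, cold, two-phase acid hydrolysis of the aminal should return the aldehyde and the water-soluble diamine salt without touching the α-stereocentre or the isopropenyl group.

Step 6
Reactants: 9 5,7-dihydroxy-2H-chromen-2-one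
Product: 10 5-hydroxy-7-methoxy-2H-chromen-2-one
Conditions: MeI (1.0 equiv), K2CO3 (1.0 equiv), acetone, rt
Reagents that add atoms: iodomethane (CI)
Why: Williamson etherification with one equivalent of MeI should go to the 7-OH, the more acidic and less hindered hydroxyl, and leave the peri 5-OH free.

Step 7
Reactants: 10 5-hydroxy-7-methoxy-2H-chromen-2-one; 11 phenylboronic acid
Product: 12 (4S)-5-hydroxy-7-methoxy-4-phenyl-3,4-dihydro-2H-chromen-2-one
Conditions: Rh(acac)(C2H4)2 (3 mol%), (S)-SEGPHOS (3.3 mol%), 1,4-dioxane/H2O (10:1), 60 °C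
Reagents that add atoms: none
Why: Rhodium-catalysed asymmetric 1,4-addition of an arylboronic acid to a coumarin (Hayashi–Miyaura reaction); the bisphosphine-bound phenylrhodium adds to one face of C4, and the (S)-ligand is chosen to give the (4S) lactone by analogy with other 4-arylchroman-2-ones made this way.

Step 8
Reactants: 12 (4S)-5-hydroxy-7-methoxy-4-phenyl-3,4-dihydro-2H-chromen-2-one; 13 (2E)-2-methylbut-2-enoyl chloride (tigloyl chloride)
Product: 14 (4S)-5-hydroxy-7-methoxy-6-[(2E)-2-methylbut-2-enoyl]-4-phenyl-3,4-dihydro-2H-chromen-2-one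
Conditions: TiCl4 (2.2 equiv), CH2Cl2, −20 → 0 °C; aq. HCl
Reagents that add atoms: none
Why: Ortho-selective Friedel–Crafts acylation of a phenol through its aryloxytitanium chloride, which delivers the acylium to C6 next to the free 5-OH; the titanium chelate of the product should resist cyclisation, and no stereocentre is formed.

Step 9
Reactants: 14 (4S)-5-hydroxy-7-methoxy-6-[(2E)-2-methylbut-2-enoyl]-4-phenyl-3,4-dihydro-2H-chromen-2-one
Product: 15 (2R,3S,10S)-5-methoxy-2,3-dimethyl-10-phenyl-2,3,9,10-tetrahydro-4H,8H-pyrano[2,3-f]chromene-4,8-dione (cis-dimethyl chromanone ring fused to the lactone)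
Conditions: (−)-quinine (20 mol%), chlorobenzene, rt
Reagents that add atoms: none
Why: Cinchona-alkaloid-catalysed intramolecular oxa-Michael addition of an o-tigloylphenol: quinine binds the phenol/enone pair and should set C2 as R with kinetic cis protonation at C3, as known for tigloylphenols of the calanolide type; the 7-OMe group leaves the 5-OH as the only nucleophile, which fixes the ring regiochemistry.

Step 10
Reactants: 15 (2R,3S,10S)-5-methoxy-2,3-dimethyl-10-phenyl-2,3,9,10-tetrahydro-4H,8H-pyrano[2,3-f]chromene-4,8-dione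
Product: 17 (2R,3R,10S)-5-hydroxy-2,3-dimethyl-10-phenyl-2,3,9,10-tetrahydro-4H,8H-pyrano[2,3-f]chromene-4,8-dione, via cis-phenol lactone 16 (not isolated)
Conditions: MgI2·OEt2 (3 equiv), toluene, 80 °C; aq. HCl/Na2S2O3
Reagents that add atoms: none
Why: MgI2 chelated between the ketone and the peri methoxy oxygen cleaves that methyl ether by iodide SN2 attack, and the resulting magnesium chelate should enolise toward C3 so that the methyl group epimerises to the diequatorial trans (2R,3R) isomer without opening of the pyranone ring (C2 untouched).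

Step 11
Reactants: 17 (2R,3R,10S)-5-hydroxy-2,3-dimethyl-10-phenyl-2,3,9,10-tetrahydro-4H,8H-pyrano[2,3-f]chromene-4,8-dione
Product: 18 methyl (3S)-3-[(2R,3R)-5,7-dihydroxy-2,3-dimethyl-4-oxo-3,4-dihydro-2H-chromen-8-yl]-3-phenylpropanoate
Conditions: MeOH, H2SO4 (cat.), 40 °C; NaHCO3 before concentration
Reagents that add atoms: methanol (CO)
Why: Acid-catalysed transesterification of the activated aryl lactone with the solvent opens it to the methyl ester and frees the 7-OH, the donor needed for both C6 alkylations; no stereocentre is affected.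

Step 12
Reactants: 18 methyl (3S)-3-[(2R,3R)-5,7-dihydroxy-2,3-dimethyl-4-oxo-3,4-dihydro-2H-chromen-8-yl]-3-phenylpropanoate; 8 (1S,3S)-2,2-dimethyl-3-(prop-1-en-2-yl)cyclobutane-1-carbaldehyde
Product: 20 methyl (3S)-3-[(2R,3R)-6-{[(1R,3S)-2,2-dimethyl-3-(prop-1-en-2-yl)cyclobutyl]methyl}-5,7-dihydroxy-2,3-dimethyl-4-oxo-3,4-dihydro-2H-chromen-8-yl]-3-phenylpropanoate, via o-quinone methide 19 (not isolated)
Conditions: L-proline (20 mol%), Hantzsch ester (1.2 equiv), CH2Cl2/EtOH (1:1), rt
Reagents that add atoms: none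
Why: Three-component reductive alkylation: amine-catalysed Knoevenagel-type condensation of the aldehyde at C6, the only free ring carbon of the acylphloroglucinol-type nucleus, gives the o-quinone methide, which is reduced at once by hydride transfer from the Hantzsch ester; no stereocentre is made or touched.

Step 13
Reactants: 21 3-methylbut-2-en-1-ol
Product: 22 tert-butyl 3-methylbut-2-en-1-yl carbonate
Conditions: Boc2O (1.2 equiv), DMAP (5 mol%), CH2Cl2, 0 °C → rt
Reagents that add atoms: di-tert-butyl dicarbonate (CC(C)(C)OC(=O)OC(=O)OC(C)(C)C)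
Why: DMAP-catalysed alkoxycarbonylation of a primary allylic alcohol; no stereocentre.

Step 14
Reactants: 20 methyl (3S)-3-[(2R,3R)-6-{[(1R,3S)-2,2-dimethyl-3-(prop-1-en-2-yl)cyclobutyl]methyl}-5,7-dihydroxy-2,3-dimethyl-4-oxo-3,4-dihydro-2H-chromen-8-yl]-3-phenylpropanoate; 22 tert-butyl 3-methylbut-2-en-1-yl carbonate
Product: 23 methyl (3S)-3-[(2R,3R,6R)-6-{[(1R,3S)-2,2-dimethyl-3-(prop-1-en-2-yl)cyclobutyl]methyl}-5-hydroxy-2,3-dimethyl-6-(3-methylbut-2-en-1-yl)-4,7-dioxo-3,4,6,7-tetrahydro-2H-chromen-8-yl]-3-phenylpropanoate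
Conditions: Pd2(dba)3·CHCl3 (2.5 mol%), (R,R)-DACH-phenyl ligand N,N'-[(1R,2R)-cyclohexane-1,2-diyl]bis[2-(diphenylphosphino)benzamide] (7.5 mol%), THF, 0 °C → rt
Reagents that add atoms: none
Why: Palladium-catalysed asymmetric allylic alkylation (Tsuji–Trost) used as a dearomatising C-prenylation: ionisation of 22 gives a π-prenyl complex and tert-butoxide, the resorcinol-type anion of 20 attacks the unsubstituted allyl terminus with its fully substituted C6 (O-prenyl ethers re-ionise), and the chiral pocket of the ligand should select the ring face and set the quaternary centre as 6R.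

Step 15
Reactants: 23 methyl (3S)-3-[(2R,3R,6R)-6-{[(1R,3S)-2,2-dimethyl-3-(prop-1-en-2-yl)cyclobutyl]methyl}-5-hydroxy-2,3-dimethyl-6-(3-methylbut-2-en-1-yl)-4,7-dioxo-3,4,6,7-tetrahydro-2H-chromen-8-yl]-3-phenylpropanoate
Product: 24 (3S)-3-[(2R,3R,6R)-6-{[(1R,3S)-2,2-dimethyl-3-(prop-1-en-2-yl)cyclobutyl]methyl}-5-hydroxy-2,3-dimethyl-6-(3-methylbut-2-en-1-yl)-4,7-dioxo-3,4,6,7-tetrahydro-2H-chromen-8-yl]-3-phenylpropanoic acid
Conditions: LiOH·H2O (4 equiv), THF/H2O (3:1), 0 °C → rt; 1 M HCl to pH 3–4 at 0 °C
Reagents that add atoms: lithium hydroxide ([Li+].[OH-])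
Why: Saponification of the methyl ester; the acidic enol of the β-triketone is deprotonated first, which should shield the chromanone from base-induced ring opening, so all six stereocentres are retained.

Compound list
1 | 3-methylbut-2-enoyl chloride | CC(C)=CC(=O)Cl | starting material
2 | trimethyl(3-methylbut-2-en-1-yl)silane | CC(C)=CC[Si](C)(C)C | starting material
3 | 3,3,6-trimethylhepta-1,5-dien-4-one (artemisia ketone) | C=CC(C)(C)C(=O)C=C(C)C | intermediate
4 | rac-3,3,5,5-tetramethylbicyclo[2.1.1]hexan-2-one (racemate; bridgeheads necessarily cis) | CC1(C)C(=O)C2CC1C2(C)C | intermediate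
5 | rac-cis-(1S*,3S*)-2,2-dimethyl-3-(prop-1-en-2-yl)cyclobutane-1-carbaldehyde (racemate, written as the pair of enantiomers) | C=C(C)[C@@H]1C[C@H](C=O)C1(C)C.C=C(C)[C@H]1C[C@@H](C=O)C1(C)C | intermediate
6 | (1R,2R)-N,N'-dimethyl-1,2-diphenylethane-1,2-diamine | CN[C@H](c1ccccc1)[C@H](NC)c1ccccc1 | starting material
7 | (4R,5R)-2-[(1S,3S)-2,2-dimethyl-3-(prop-1-en-2-yl)cyclobutyl]-1,3-dimethyl-4,5-diphenylimidazolidine | C=C(C)[C@@H]1C[C@H](C2N(C)[C@H](c3ccccc3)[C@@H](c3ccccc3)N2C)C1(C)C | intermediate
8 | (1S,3S)-2,2-dimethyl-3-(prop-1-en-2-yl)cyclobutane-1-carbaldehyde | C=C(C)[C@@H]1C[C@H](C=O)C1(C)C | intermediate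
9 | 5,7-dihydroxy-2H-chromen-2-one | O=c1ccc2c(O)cc(O)cc2o1 | starting material
10 | 5-hydroxy-7-methoxy-2H-chromen-2-one | COc1cc(O)c2ccc(=O)oc2c1 | intermediate
11 | phenylboronic acid | OB(O)c1ccccc1 | starting material
12 | (4S)-5-hydroxy-7-methoxy-4-phenyl-3,4-dihydro-2H-chromen-2-one | O=C1C[C@@H](c2ccccc2)c2c(O)cc(OC)cc2O1 | intermediate
13 | (2E)-2-methylbut-2-enoyl chloride | C/C=C(\C)C(=O)Cl | starting material
14 | (4S)-5-hydroxy-7-methoxy-6-[(2E)-2-methylbut-2-enoyl]-4-phenyl-3,4-dihydro-2H-chromen-2-one | O=C1C[C@@H](c2ccccc2)c2c(O)c(C(=O)/C(C)=C/C)c(OC)cc2O1 | intermediate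
15 | (2R,3S,10S)-5-methoxy-2,3-dimethyl-10-phenyl-2,3,9,10-tetrahydro-4H,8H-pyrano[2,3-f]chromene-4,8-dione | O=C1C[C@@H](c2ccccc2)c2c3O[C@H](C)[C@H](C)C(=O)c3c(OC)cc2O1 | intermediate
16 | (2R,3S,10S)-5-hydroxy-2,3-dimethyl-10-phenyl-2,3,9,10-tetrahydro-4H,8H-pyrano[2,3-f]chromene-4,8-dione | O=C1C[C@@H](c2ccccc2)c2c3O[C@H](C)[C@H](C)C(=O)c3c(O)cc2O1 | intermediate (not isolated)
17 | (2R,3R,10S)-5-hydroxy-2,3-dimethyl-10-phenyl-2,3,9,10-tetrahydro-4H,8H-pyrano[2,3-f]chromene-4,8-dione | O=C1C[C@@H](c2ccccc2)c2c3O[C@H](C)[C@@H](C)C(=O)c3c(O)cc2O1 | intermediate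
18 | methyl (3S)-3-[(2R,3R)-5,7-dihydroxy-2,3-dimethyl-4-oxo-3,4-dihydro-2H-chromen-8-yl]-3-phenylpropanoate | COC(=O)C[C@@H](c1ccccc1)c1c(O)cc(O)c2c1O[C@H](C)[C@@H](C)C2=O | intermediate
19 | methyl (3S)-3-[(2R,3R)-6-{[(1R,3S)-2,2-dimethyl-3-(prop-1-en-2-yl)cyclobutyl]methylidene}-5-hydroxy-2,3-dimethyl-4,7-dioxo-3,4,6,7-tetrahydro-2H-chromen-8-yl]-3-phenylpropanoate (o-quinone methide, alkene geometry not defined) | COC(=O)C[C@@H](c1ccccc1)C1=C2O[C@H](C)[C@@H](C)C(=O)C2=C(O)C(=C[C@H]3C[C@@H](C(C)=C)C3(C)C)C1=O | intermediate (not isolated)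
20 | methyl (3S)-3-[(2R,3R)-6-{[(1R,3S)-2,2-dimethyl-3-(prop-1-en-2-yl)cyclobutyl]methyl}-5,7-dihydroxy-2,3-dimethyl-4-oxo-3,4-dihydro-2H-chromen-8-yl]-3-phenylpropanoate | COC(=O)C[C@@H](c1ccccc1)c1c(O)c(C[C@H]3C[C@@H](C(C)=C)C3(C)C)c(O)c2c1O[C@H](C)[C@@H](C)C2=O | intermediate
21 | 3-methylbut-2-en-1-ol | CC(C)=CCO | starting material
22 | tert-butyl 3-methylbut-2-en-1-yl carbonate | CC(C)=CCOC(=O)OC(C)(C)C | intermediate
23 | methyl (3S)-3-[(2R,3R,6R)-6-{[(1R,3S)-2,2-dimethyl-3-(prop-1-en-2-yl)cyclobutyl]methyl}-5-hydroxy-2,3-dimethyl-6-(3-methylbut-2-en-1-yl)-4,7-dioxo-3,4,6,7-tetrahydro-2H-chromen-8-yl]-3-phenylpropanoate | C=C(C)[C@@H]1C[C@H](C[C@@]2(CC=C(C)C)C(=O)C([C@@H](CC(=O)OC)c3ccccc3)=C3O[C@H](C)[C@@H](C)C(=O)C3=C2O)C1(C)C | intermediate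
24 | (3S)-3-[(2R,3R,6R)-6-{[(1R,3S)-2,2-dimethyl-3-(prop-1-en-2-yl)cyclobutyl]methyl}-5-hydroxy-2,3-dimethyl-6-(3-methylbut-2-en-1-yl)-4,7-dioxo-3,4,6,7-tetrahydro-2H-chromen-8-yl]-3-phenylpropanoic acid | C=C(C)[C@@H]1C[C@H](C[C@@]2(CC=C(C)C)C(=O)C([C@@H](CC(=O)O)c3ccccc3)=C3O[C@H](C)[C@@H](C)C(=O)C3=C2O)C1(C)C | target

Total step count: 15. Longest linear sequence: 9 steps (9 → 24 through steps 6–12, 14 and 15); the cyclobutane branch (steps 1–5) and the carbonate (step 13) are convergent.

Steps most likely to fail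

Step 14. What may go wrong is poor facial selectivity at C6, because the existing stereocentres of 20 are remote and the outcome rests on the ligand alone, together with O-prenylation that does not funnel back to carbon. The fallback sets out from 20 and comes back at 23. It gives up catalyst control: base-mediated alkylative dearomatisation with prenyl bromide (NaOMe, MeOH, 0 °C) should give 23 together with its 6S epimer F1, and the two C6 epimers are separated by preparative HPLC before step 15.

Step 12. What may go wrong is slow condensation of the hindered α-branched aldehyde, capture of the quinone methide 19 by a second molecule of 18 or by the cis isopropenyl group before hydride transfer, and α-epimerisation of 8 through its enamine. The fallback sets out from 18 and 8 and comes back at 20. It replaces the condensation by a cross-coupling. Compound 18 is iodinated at C6 (N-iodosuccinimide, CH2Cl2, 0 °C) to aryl iodide F2. Aldehyde 8 is reduced (NaBH4, MeOH, 0 °C) to alcohol F3, converted by the Appel reaction (I2, PPh3, imidazole) into alkyl iodide F4, and this is turned into alkylzinc iodide F5 (Zn dust, LiCl, THF). Negishi coupling of F2 with excess F5 (Pd(OAc)2, CPhos, THF, rt; the first equivalents are consumed by the two phenols) should then give 20.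

Step 3. What may go wrong is secondary photolysis of the product aldehyde (decarbonylation, or intramolecular Paternò–Büchi addition to the isopropenyl group) and loss of CO from the acyl radical. The fallback sets out from 4 and comes back at 5 without light. Ketone 4 is reduced (NaBH4, MeOH) to bicyclic alcohol F6, which is treated with Pb(OAc)4 and catalytic Cu(OAc)2 (pyridine, benzene, 80 °C). The alkoxy radical cleaves the same C–CMe2 bond by β-fragmentation, and the tertiary radical is oxidised by divalent copper to the terminal alkene, which should give 5.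

Further compounds
F1 | step 14 | methyl (3S)-3-[(2R,3R,6S)-6-{[(1R,3S)-2,2-dimethyl-3-(prop-1-en-2-yl)cyclobutyl]methyl}-5-hydroxy-2,3-dimethyl-6-(3-methylbut-2-en-1-yl)-4,7-dioxo-3,4,6,7-tetrahydro-2H-chromen-8-yl]-3-phenylpropanoate | C=C(C)[C@@H]1C[C@H](C[C@]2(CC=C(C)C)C(=O)C([C@@H](CC(=O)OC)c3ccccc3)=C3O[C@H](C)[C@@H](C)C(=O)C3=C2O)C1(C)C
F2 | step 12 | methyl (3S)-3-[(2R,3R)-5,7-dihydroxy-6-iodo-2,3-dimethyl-4-oxo-3,4-dihydro-2H-chromen-8-yl]-3-phenylpropanoate | COC(=O)C[C@@H](c1ccccc1)c1c(O)c(I)c(O)c2c1O[C@H](C)[C@@H](C)C2=O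
F3 | step 12 | [(1S,3S)-2,2-dimethyl-3-(prop-1-en-2-yl)cyclobutyl]methanol | C=C(C)[C@@H]1C[C@H](CO)C1(C)C
F4 | step 12 | (1S,3S)-1-(iodomethyl)-2,2-dimethyl-3-(prop-1-en-2-yl)cyclobutane | C=C(C)[C@@H]1C[C@H](CI)C1(C)C
F5 | step 12 | {[(1S,3S)-2,2-dimethyl-3-(prop-1-en-2-yl)cyclobutyl]methyl}zinc iodide | C=C(C)[C@@H]1C[C@H](C[Zn]I)C1(C)C
F6 | step 3 | rac-3,3,5,5-tetramethylbicyclo[2.1.1]hexan-2-ol (mixture of C2 epimers) | CC1(C)C(O)C2CC1C2(C)C
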